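The earlier runs and the new flask were computed with constants of no real substance; noise was put on by code.

| flask | substrate | partner | remark | time |
|---|---|---|---|---|
| maple | 0.0080 M | 0.018 M | run made earlier |  |
| larch | 0.024 M | 0.018 M | run made earlier |  |
| winter | 0.012 M | 0.0180 M |  | 4.0 d |
| summer | 0.012 M | 0.0240 M |  | 4.0 d |
| dawn | 0.012 M | 0.0300 M |  | 4.0 d |

| run | time / d | bis adduct / % | mono adduct / % |
|---|---|---|---|
| maple | 0.333 | 40.3 | 40.0 |
| maple | 0.625 | 47.2 | 39.0 |
| maple | 1.04 | 50.5 | 38.2 |
| maple | 1.25 | 51.8 | 38.0 |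
| maple | 1.67 | 52.8 | 37.8 |
| maple | 2.08 | 53.0 | 37.4 |
| maple | 2.50 | 53.0 | 37.2 |
| larch | 0.208 | 7.4 | 28.9 |
| larch | 0.333 | 8.2 | 28.7 |
| larch | 0.417 | 7.6 | 29.0 |
| larch | 0.625 | 6.8 | 29.0 |
| larch | 1.04 | 7.7 | 29.1 |
| larch | 1.67 | 8.0 | 28.9 |
| larch | 2.50 | 7.2 | 28.2 |

(scatter of a reading: 0.3 percentage points)

- candidate steps: substrate + partner -> mono adduct; substrate + partner -> other mono adduct; partner + mono adduct -> bis adduct; partner + other mono adduct -> bis adduct; partner -> decomposed reagent; substrate <-> dormant form

* amount of bis adduct at the end, in percent of the substrate charged, for each flask in turn (winter, summer, dawn)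

1. Larch could not give every substrate even one partner, for 0.018 M of partner stood against 0.024 M of substrate. I therefore took partner as the limiting reagent there and as wholly bound. I also took the first additions as settled early, since mono adduct read 28.9% at 0.208 d and barely moved afterwards. The larch balance then put 43.2% of first addition on mono adduct and 56.8% on other mono adduct.

2. In maple, bis adduct climbed to 40.3% at 0.333 d, bent, and levelled at 53.0% by 2.08 d. I booked the unseen 9.80% as surviving other mono adduct. Its exposure, the logarithm of starting share over surviving share, was 1.76. Mono adduct fell 0.0856 as fast on that logarithmic scale.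

3. The maple balance left 0.00576 M of partner decomposed. Dividing by exposure gave the break-even concentration c*, the c(other mono adduct) at which that adduct catches partner as fast as partner decomposes: 0.00328 M.

4. A flask levels where c(partner) charged beyond c(substrate) equals the bis adduct made plus c* times exposure. I reckoned three trial exposures:
   - Winter, 0.7: 31.1% bis adduct, demand a shade over the surplus.
   - Summer, 1.70: 52.3%, a shade under.
   - Dawn, 3: 63.8%, also under.

5. The forecast, which “balanced partner against exposure”, gave 31%, 52% and 64%.

6. The flasks gave 32.8%, 52.9% and 64.3%.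

    substrate + partner → mono adduct (k = 34.0 M⁻¹ h⁻¹)
    substrate + partner → other mono adduct (k = 39.0 M⁻¹ h⁻¹)
    partner + mono adduct → bis adduct (k = 2.30 M⁻¹ h⁻¹)
    partner + other mono adduct → bis adduct (k = 29.0 M⁻¹ h⁻¹)
    partner → decomposed reagent (k = 0.0670 h⁻¹)
    substrate ⇌ dormant form (K = 5.30, k = 0.0310 h⁻¹)

Winter ended at 4.00 d with c(other mono adduct) at 0.00236 M, against the 0.00328 M I had reckoned for c*, and 0.00299 M of decomposed reagent. Dawn ended with c(other mono adduct) at 1.19 × 10⁻⁴ M, far below c*, and 0.0105 M of decomposed reagent.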